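(The readings are simulated on assumed constants; scatter was added.)

**The trap.** The share of L in the dawn flask looks like one number, yet it is a sum over running odds that keep falling. Running odds mean the rate of L over the rate of E, the instantaneous selectivity.

| setting | dawn | dusk | flask |
|---|---|---|---|
| J | 0.30 M | 0.30 M | 0.30 M |
| X | 0.24 M | 0.36 M | 0.240 M |
| Z | 0.27 M | 0.27 M | 0.270 M |
| remark | the very flask that is asked about, followed so far | run made earlier |  |
| time |  |  | 6.0 h |

| run | time / h | L / % | E / % |
|---|---|---|---|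
| dawn | 0.333 | 49.2 | 24.8 |
| dawn | 0.667 | 55.7 | 39.3 |
| dawn | 1.00 | 56.0 | 42.0 |
| dawn | 1.33 | 56.0 | 44.2 |
| dawn | 1.50 | 57.7 | 44.8 |
| dawn | 2.00 | 56.3 | 42.8 |
| dawn | 2.50 | 56.7 | 43.4 |
| dusk | 0.333 | 56.3 | 17.0 |
| dusk | 0.667 | 65.8 | 26.3 |
| dusk | 1.00 | 70.1 | 33.4 |
| dusk | 1.33 | 70.2 | 31.7 |
| dusk | 1.50 | 69.0 | 32.6 |
| dusk | 2.00 | 69.3 | 30.8 |
| dusk | 2.50 | 68.9 | 30.3 |

(readings scatter by 1 percentage point)

* share of L in L plus E at 40 s
* share of L in L plus E at 6.0 h

**Rival strength.** Suppose the running odds equal the unspent X, D counted, divided by a steady strength S. Then S is the E made divided by the logarithm of charged over unspent X. The last dusk reading gives 0.106 M, the rival strength. The last dawn reading gives 0.106 M.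

**In decades.** At steady S, each 0.245 M of E costs one decade of odds. Reckoned at that S, dawn odds start near 2.25. They lose 0.532 of a decade and end near 0.656. L plus E reads 100%, so I take the last dawn share, 56.6%, for the late answer.

**Early odds.** G starts from nothing. The first dawn reading gives a mean strength of 0.0779 M, which implies a rise time near 0.0892 h. Over 40 s, S then averages 0.00663 M, so I expect 97.3%.

**Forecast.** The forecast gives 96% (86% to 99.5%), lower than mine, and 56.5% (55.5% to 57.5%), holding that “G builds up gradually from zero as Z dissolves”.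

**Result.** The flask gives 94.6% at 40 s and 56.2% at 6.0 h.

    X + Q → L (k = 15.0 M⁻¹ min⁻¹)
    G + Q → E (k = 24.0 M⁻¹ min⁻¹)
    J → Q (k = 0.0680 min⁻¹)
    X ⇌ D (K = 1.60, k = 0.0250 min⁻¹)
    Z ⇌ G, rate k5*(cs5 - [G]) while solid is left; crystals form when [G] > cs5 (solubility = 0.0530 M, k = 0.440 min⁻¹)

**Why steady.** The flask's E, 0.131 M, spends 0.535 of a decade. G stands at 0.0495 M after 0.600 h and 0.0530 M after 6.00 h. The low solubility of G, which also sets how fast it dissolves, is the main reason for the flask's early share: the run without it gives 35.7% at 40 s, against 94.6%. It is also part of the reason for the flask's late share: at 6.0 h that run gives 34.0%, against 56.2%.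

**Second flask.** With 0.60 M of X, iterating the same S gives E of 0.0573 M, a share of 80.9%. That neighbour computes to 81.5%.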